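# Proposed total synthesis of CNP0147326.4 by anionic oxy-Cope ring expansion through C8–C9

## The problem

The target is a germacranolide. Germacrane numbering is used throughout: carbocycle C1–C10, formyl C14 on C10, hydroxymethyl C15 on C4, lactone carbons C11–C13 on C7. "Ring-cis" means that the two ring carbons are cis on the double bond.

- **Ring and alkenes.** The ten-membered carbocycle carries two ring-cis trisubstituted alkenes, C1=C10 and C4=C5. End-to-end closure of such a ring is penalised by strain and entropy.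
- **Stereocentres.** Four contiguous stereocentres (6R,7S,8S,9S) sit on one flank, with a trans-fused α-methylene-γ-lactone across C6/C7. C8 and C9 are the two oxygen-bearing carbons that no neighbour can control if they are made late. Once they exist, C7 and C6 can be set from the ring conformation by attack on its outer face.
- **Sensitive groups.** O8 (methacrylate) and O9 (acetate) are neighbours and need orthogonal masking; acyl migration between them is a risk. The α-methylene lactone and the methacrylate are Michael acceptors. The C9 acetate next to the C1=C10–C14 enal is a Baylis–Hillman-type acetate that nucleophiles can displace. These groups must come last and under non-nucleophilic conditions.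
- **Enabling feature.** The C8–C9 bond joins the two carbinol carbons and lies 1,6 to the C1/C6 pair. If C1 is reconnected to C6, the atoms C1–C6 with the C4=C5 alkene form a cyclohex-2-en-1-ol. The atoms C8=C7–C6(O)–C1–C10=C9 then form a 3-oxy-1,5-diene, so a [3,3] shift makes C8–C9 and leaves the carbonyl on C6, where the lactone oxygen is needed.
- **C1=C10 geometry.** In the ring-cis enal C2 is trans to the formyl group. This is the thermodynamically preferred arrangement of a 2-alkyl-2-enal and avoids a trans-cyclodecene, so this geometry can be corrected at the aldehyde stage.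

## Retrosynthesis

**End game, 36 back to 33.** The target 36 is reached from silyl ether 35 by C15–O desilylation, and 35 from hydroxy enal 34 by acetylation. The C1=C10 bond of 34 is taken back to its ring-trans isomer 33. This cut is preferred to building the ring-cis bond in the ring-forming step, because the ring expansion below delivers ring-trans reliably and the enal is the one stage where the double bond can equilibrate. The forward step is a thermodynamic isomerisation with no ionic intermediate next to the C9 oxygen.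

**Acyl and oxidation pattern, 33 back to 29.** Enal 33 comes from 9,14-diol 32 by selective oxidation of the primary allylic alcohol, and 32 from acetonide 31. Methacrylate 31 comes from alcohol 30, and 30 from PMB ether 29. O9 and O14 are masked together as one isopropylidene acetal and O8 as a PMB ether. This gives the orthogonality that O8 and O9 need with two protecting groups instead of three. The methacrylate, which migrates less readily than an acetate, is installed before O9 is uncovered.

**Lactone, 29 back to 22.** The exocyclic methylene (C13) of 29 is removed to Mannich base 27 and then lactone 26. The lactone is opened to 6,12-diol 24, which comes from silyl ether 23, and the C6 carbinol is taken back to ketone 22. Oxidative lactonisation of a 1,4-diol keeps the C6 configuration and needs no acid; an acetal side chain would need acid and would compete with the acetonide. The forward reduction must add hydride to the outer face of the C6 carbonyl.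

**Key disconnection, 22 back to 19.** C8–C9 is cut and C1–C6 reconnected. Dienone 22 becomes the 1,6-dialkenylcyclohex-2-en-1-ol 19: two rings fewer in the sense of strain, two stereocentres exchanged for two on a six-membered ring.

- Cutting C7–C8 or C9–C10 instead would leave an acyclic closure of a ten-membered ring.
- The relative configuration of 19 is chosen as trans (both arms equatorial). A ketone adds a nucleophile anti to its α′-substituent, and the trans carbinol has a single chair available. That chair gives the C1=C10 bond ring-trans.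
- The cis carbinol would give ring-cis directly through a chair with C2 axial. It is the minor product of ketone addition and has a second chair that leads to the wrong C8/C9 sense, so it is not used.
- The forward reaction must form C8–C9 with both ether oxygens equatorial and must protonate the resulting C6 enolate at C7 from the outer face.

**Carbinol, 19 back to 9 and 17.** The C6–C7 bond is cut to enone 9 and alkenyl iodide 17. The E geometry of 17 (iodine trans to the PMB ether oxygen) is what places O8 equatorial in the chair. The forward addition needs a non-basic alkenylmetal, because the α′-hydrogen of 9 is acidic.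

**Enone arm, 9 back to 5 and 7, then 4, 3, 1 and 6.** The C1–C10 bond is cut to silyl dienol ether 5 and dioxinyl triflate 7.

- The 4H-1,3-dioxin ring locks O9 cis to C14. The enol ether geometry that the chair needs is therefore built into the arm, and it later becomes the O9/O14 acetonide.
- Triflate 7 is the enol triflate of 2,2-dimethyl-1,3-dioxan-5-one 6.
- Dienol ether 5 comes from enone 4, and 4 from 3-(hydroxymethyl)cyclohexenone 3, the Birch product of 3-methoxybenzyl alcohol 1.
- The forward coupling must set the α′-centre of 9 as R under conditions that do not enolise it.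

**Alkenyl iodide, 17 back to 15, 12, 13, 10 and 11.** Iodide 17 comes from ynol ether 15 by syn H–I addition. Ynol ether 15 comes from dichlorovinyl ether 12 and iodide 13, and 12 from 4-methoxybenzyl alcohol 10 and trichloroethylene 11. This fixes the geometry by a syn hydrometallation instead of an unselective enol ether halogenation.

## Roads not taken

**Alternative 1:** Two-carbon ring expansion of an eight-membered enamine.

- Cut: C1–C2 and C9–C10.
- Forward key step: an enamine double bond in an eight-membered ring adds an acetylenic ester. The cyclobutene opens to the ten-membered dienamine ester A1.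
- Merits: C14 arrives on C10 at the carboxyl level. C6, C7 and C8 could be set on the smaller ring. No strong base is needed.
- Weak points for this target:
  - The precursor is itself a medium ring with three contiguous stereocentres.
  - The enamine must form toward C2 and not toward the oxygenated C8.
  - A1 has its unsaturation at C1=C2 and C9=C10, with C9 at the ketone level. The C9 stereocentre is not made, the diene must be transposed to C1=C10, and the ester must be reduced.
- Comparison: this road is better in that C14 needs no late oxidation and the C1=C10 bond is not made with the wrong geometry. The chosen plan sets against it that C8 and C9 are both created in the ring-forming step and that its precursor is a six-membered ring.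

**Alternative 2:** Silylene-locked boat Cope rearrangement of an elemane aldehyde.

- Cut: C2–C3, with C5–C10 reconnected.
- Forward key step: a thermal [3,3] shift through a boat enforced by a 6,9-O-silylene bridge gives A2.
- Merits: all four stereocentres are set beforehand on a cyclohexane. Both alkenes come out ring-cis from the boat. The conditions are neutral. A2 already carries the formyl group and the acrylate arm.
- Weak points for this target:
  - The equilibrium between 1,2-dialkenylcyclohexanes and cyclodeca-1,5-dienes normally lies on the six-membered side. Only conjugation of C1=C10 with the formyl group pulls it forward.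
  - The bridged boat precursor with a quaternary C10 is a demanding compound.
  - An enal and an acrylate would be heated together.
- Comparison: this road is better in alkene geometry and needs no isomerisation step. The chosen plan sets against it an irreversible driving force, since the alkoxide becomes an enolate.

**Alternative 3:** Macrocyclising Barbier allylation at C7–C8.

- Cut: C7–C8.
- Forward key step: a low-valent metal inserts into an allylic C13–Br bond of a butenolide and the allylmetal attacks a C8 aldehyde, giving A3.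
- Merits: it is the most convergent road. The α-methylene lactone, C6 and both ring-cis alkenes are in place before closure. A3 is only a handful of steps from the target, so step economy after ring closure is better than in the chosen route.
- Weak points for this target:
  - A ten-membered ring with two ring-cis trisubstituted alkenes must be closed by an end-to-end C–C bond formation.
  - Two stereocentres (C7, C8) form in the closure under control of C6 and an epimerisable C9 only.
  - The open-chain precursor needs two Z-trisubstituted alkenes made stereoselectively.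
- Comparison: the chosen plan sets against it a unimolecular σ-bond exchange from a six-membered ring and a closed chair for C8/C9. It pays for this with a longer end game and one isomerisation.

Key step: step 10

## Route

Assumption: the sense of asymmetric induction in step 5 cannot be predicted with confidence; the ligand antipode that gives (6R)-9 is meant, and (R)-DTBM-SEGPHOS stands for it.

Step 1
Reactants: 1 (3-methoxyphenyl)methanol
Product: 3 3-(hydroxymethyl)cyclohex-2-en-1-one, via dihydroanisole 2 (not isolated)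
Conditions: Li, NH3(l), THF, t-BuOH, −78 °C; then 1 M HCl, THF, rt
Reagents that add atoms: water, O
Why: Birch reduction leaves both donor-substituted carbons sp2; acid hydrolysis of the enol ether and migration of the β,γ-alkene into conjugation should give the 3-substituted enone. No stereocentre is formed.

Step 2
Reactants: 3 3-(hydroxymethyl)cyclohex-2-en-1-one
Product: 4 3-{[(tert-butyldiphenylsilyl)oxy]methyl}cyclohex-2-en-1-one
Conditions: TBDPSCl, imidazole, DMF, rt
Reagents that add atoms: tert-butyl(chloro)diphenylsilane, CC(C)(C)[Si](Cl)(c1ccccc1)c1ccccc1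
Why: Standard silylation of a primary alcohol; the TBDPS ether should survive every later step and is removed last.

Step 3
Reactants: 4 3-{[(tert-butyldiphenylsilyl)oxy]methyl}cyclohex-2-en-1-one
Product: 5 tert-butyl{[3-(trimethylsilyloxy)cyclohexa-1,3-dien-1-yl]methoxy}diphenylsilane
Conditions: LDA, THF, −78 °C; TMSCl, −78 → 0 °C; non-aqueous work-up
Reagents that add atoms: chlorotrimethylsilane, C[Si](C)(C)Cl
Why: Kinetic deprotonation of the enone at the α′-carbon (C1) and O-silylation give the cross-conjugated silyl dienol ether, which fixes the site of the next C–C bond.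

Step 4
Reactants: 6 2,2-dimethyl-1,3-dioxan-5-one
Product: 7 2,2-dimethyl-4H-1,3-dioxin-5-yl trifluoromethanesulfonate
Conditions: LiHMDS, THF, −78 °C; PhNTf2, −78 → 0 °C
Reagents that add atoms: N-phenylbis(trifluoromethanesulfonimide), O=S(=O)(N(c1ccccc1)S(=O)(=O)C(F)(F)F)C(F)(F)F
Why: Enolisation and O-triflation of the symmetrical ketone give one enol triflate; its ring holds the enol ether oxygen cis to the CH2O carbon.

Step 5
Reactants: 5 tert-butyl{[3-(trimethylsilyloxy)cyclohexa-1,3-dien-1-yl]methoxy}diphenylsilane; 7 2,2-dimethyl-4H-1,3-dioxin-5-yl trifluoromethanesulfonate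
Product: 9 (6R)-3-{[(tert-butyldiphenylsilyl)oxy]methyl}-6-(2,2-dimethyl-4H-1,3-dioxin-5-yl)cyclohex-2-en-1-one, via tributyltin enolate 8 (not isolated)
Conditions: Bu3SnF, Pd2(dba)3 (2.5 mol%), (R)-DTBM-SEGPHOS (6 mol%), toluene, 40 °C
Reagents that add atoms: none
Why: Palladium-catalysed α-alkenylation of a tin enolate with an alkenyl triflate (Kosugi–Migita type, enantioselective form); the chiral bisphosphine on the alkenylpalladium selects the enolate face and sets C1 as R. The neutral, fluoride-mediated conditions should keep the new tertiary α′-centre from enolising.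

Step 6
Reactants: 10 (4-methoxyphenyl)methanol; 11 trichloroethylene
Product: 12 1-({[(E)-1,2-dichloroethenyl]oxy}methyl)-4-methoxybenzene
Conditions: KH, THF, 0 °C → rt
Reagents that add atoms: none
Why: The alkoxide eliminates HCl from trichloroethylene and adds anti to the dichloroacetylene formed, the usual entry to 1,2-dichlorovinyl ethers.

Step 7
Reactants: 12 1-({[(E)-1,2-dichloroethenyl]oxy}methyl)-4-methoxybenzene; 13 tert-butyl(2-iodoethoxy)dimethylsilane
Product: 15 tert-butyl({4-[(4-methoxybenzyl)oxy]but-3-yn-1-yl}oxy)dimethylsilane, via lithium alkoxyacetylide 14 (not isolated)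
Conditions: n-BuLi (2.2 equiv), THF, −78 → −40 °C; then 13, DMPU, −78 °C → rt
Reagents that add atoms: none
Why: Dehydrochlorination and Cl–Li exchange give the lithium alkoxyacetylide, which is alkylated by the primary iodide (SN2); this brings in C11 and C12 at the alcohol level.

Step 8
Reactants: 15 tert-butyl({4-[(4-methoxybenzyl)oxy]but-3-yn-1-yl}oxy)dimethylsilane
Product: 17 tert-butyl({(3E)-3-iodo-4-[(4-methoxybenzyl)oxy]but-3-en-1-yl}oxy)dimethylsilane, via alkenylzirconocene 16 (not isolated)
Conditions: Cp2Zr(H)Cl, THF, rt; then I2, 0 °C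
Reagents that add atoms: iodine, II
Why: syn-Hydrozirconation of the polarised ynol ether should place hydride on the oxygen-bearing carbon and zirconium on the other; iodinolysis with retention gives iodine trans to the ether oxygen.

Step 9
Reactants: 17 tert-butyl({(3E)-3-iodo-4-[(4-methoxybenzyl)oxy]but-3-en-1-yl}oxy)dimethylsilane; 9 (6R)-3-{[(tert-butyldiphenylsilyl)oxy]methyl}-6-(2,2-dimethyl-4H-1,3-dioxin-5-yl)cyclohex-2-en-1-one
Product: 19 (1R,6R)-1-{(1E)-4-[(tert-butyldimethylsilyl)oxy]-1-[(4-methoxybenzyl)oxy]but-1-en-2-yl}-3-{[(tert-butyldiphenylsilyl)oxy]methyl}-6-(2,2-dimethyl-4H-1,3-dioxin-5-yl)cyclohex-2-en-1-ol, via alkenyllithium 18 (not isolated)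
Conditions: t-BuLi (2.1 equiv), Et2O, −78 °C; anhydrous CeCl3, THF, −78 °C; then 9, −78 °C
Reagents that add atoms: none
Why: Iodine–lithium exchange with retention, transmetallation to the non-basic organocerium reagent and 1,2-addition to the enone. The nucleophile should add anti to the α′-dioxinyl arm, whose flank covers the syn face, so the two arms end trans and the carbinol carbon (C6) is R.

Step 10
Reactants: 19 (1R,6R)-1-{(1E)-4-[(tert-butyldimethylsilyl)oxy]-1-[(4-methoxybenzyl)oxy]but-1-en-2-yl}-3-{[(tert-butyldiphenylsilyl)oxy]methyl}-6-(2,2-dimethyl-4H-1,3-dioxin-5-yl)cyclohex-2-en-1-ol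
Product: 22 (7R,8S,9S)-12-[(tert-butyldimethylsilyl)oxy]-15-[(tert-butyldiphenylsilyl)oxy]-9,14-(isopropylidenedioxy)-8-[(4-methoxybenzyl)oxy]-13-norgermacra-1(10),4-dien-6-one (C1=C10 ring-trans; C4=C5 ring-cis), via potassium alkoxide 20 (not isolated), via potassium enolate 21 (not isolated)
Conditions: KH, 18-crown-6, THF, 0 °C → rt; then AcOH, THF, −78 °C
Reagents that add atoms: none
Why: Anionic oxy-Cope rearrangement, closest known type the KH/18-crown-6 ring expansion of 1,2-dialkenylcyclohex-2-enols to cyclodeca-1,5-dienones: the alkoxide 20 weakens C1–C6 and the 3-oxido-1,5-diene C8=C7–C6(O−)–C1–C10=C9 undergoes a concerted [3,3] shift. The ten-membered ring is closed by ring expansion, C8–C9 forming as the shared C1–C6 bond breaks, not by end-to-end cyclisation. With both arms equatorial only one chair is open to 19, with C5 and C2 equatorial and O− and H1 axial. C8 and C9 are controlled by this chair together with the E enol ether and the dioxin ring, which put O8 and O9 equatorial; suprafacial bonding then gives 8S,9S as the C1 and C6 centres are consumed. The equatorial C2 gives the ring-trans C1=C10 bond (corrected in step 20), C4=C5 stays ring-cis, and the equatorial C5 gives the ring-E enolate 21. C7 is set by protonation of 21 at −78 °C on its outer face, the inner face being covered by the C1=C10 unit, which gives 7R. The step needs chair over boat, secured by the diequatorial arms, and no loss of the C8 alkoxide from 21; in the ring-E enolate the C8–C9 bond, not the C8–O bond, lies over the π system, and the cold quench keeps the enolate short-lived.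

Step 11
Reactants: 22 (7R,8S,9S)-12-[(tert-butyldimethylsilyl)oxy]-15-[(tert-butyldiphenylsilyl)oxy]-9,14-(isopropylidenedioxy)-8-[(4-methoxybenzyl)oxy]-13-norgermacra-1(10),4-dien-6-one
Product: 23 (6R,7S,8S,9S)-12-[(tert-butyldimethylsilyl)oxy]-15-[(tert-butyldiphenylsilyl)oxy]-9,14-(isopropylidenedioxy)-8-[(4-methoxybenzyl)oxy]-13-norgermacra-1(10),4-dien-6-ol
Conditions: NaBH4, CeCl3·7H2O, MeOH/THF, −78 °C
Reagents that add atoms: none
Why: Luche 1,2-reduction of the enone. With the C5–C6–C7–C8 segment anti, hydride should attack the carbonyl face anti to the C7 side chain (Felkin sense, outer face), which places O6 trans to C11 as the trans-lactone needs (6R).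

Step 12
Reactants: 23 (6R,7S,8S,9S)-12-[(tert-butyldimethylsilyl)oxy]-15-[(tert-butyldiphenylsilyl)oxy]-9,14-(isopropylidenedioxy)-8-[(4-methoxybenzyl)oxy]-13-norgermacra-1(10),4-dien-6-ol
Product: 24 (6R,7S,8S,9S)-15-[(tert-butyldiphenylsilyl)oxy]-9,14-(isopropylidenedioxy)-8-[(4-methoxybenzyl)oxy]-13-norgermacra-1(10),4-diene-6,12-diol
Conditions: HF·pyridine, pyridine, THF, 0 °C
Reagents that add atoms: none
Why: Buffered fluoride should cleave the primary TBS ether well before the primary TBDPS ether and leaves the acetonide and the PMB ether alone.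

Step 13
Reactants: 24 (6R,7S,8S,9S)-15-[(tert-butyldiphenylsilyl)oxy]-9,14-(isopropylidenedioxy)-8-[(4-methoxybenzyl)oxy]-13-norgermacra-1(10),4-diene-6,12-diol
Product: 26 (6R,7S,8S,9S)-15-[(tert-butyldiphenylsilyl)oxy]-9,14-(isopropylidenedioxy)-8-[(4-methoxybenzyl)oxy]-13-norgermacra-1(10),4-dien-12,6-olide, via lactol 25 (not isolated)
Conditions: TEMPO (20 mol%), PhI(OAc)2 (2.5 equiv), CH2Cl2, rt
Reagents that add atoms: none
Why: Oxoammonium oxidation of the primary alcohol, lactol formation with the C6 hydroxyl and a second oxidation give the γ-lactone (oxidative lactonisation of a 1,4-diol). C6 keeps its configuration, and O8 is still protected, so only the 6,12-lactone can form.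

Step 14
Reactants: 26 (6R,7S,8S,9S)-15-[(tert-butyldiphenylsilyl)oxy]-9,14-(isopropylidenedioxy)-8-[(4-methoxybenzyl)oxy]-13-norgermacra-1(10),4-dien-12,6-olide
Product: 27 (6R,7S,8S,9S)-15-[(tert-butyldiphenylsilyl)oxy]-13-(dimethylamino)-9,14-(isopropylidenedioxy)-8-[(4-methoxybenzyl)oxy]germacra-1(10),4-dien-12,6-olide (C11 epimers)
Conditions: LDA, THF, −78 °C; CH2=NMe2+ I−, −78 °C → rt
Reagents that add atoms: N,N-dimethylmethyleneiminium iodide (Eschenmoser's salt), C=[N+](C)C.[I-]
Why: Mannich reaction of the lactone enolate brings in C13; the C11 configuration is irrelevant because it is lost in the next step.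

Step 15
Reactants: 27 (6R,7S,8S,9S)-15-[(tert-butyldiphenylsilyl)oxy]-13-(dimethylamino)-9,14-(isopropylidenedioxy)-8-[(4-methoxybenzyl)oxy]germacra-1(10),4-dien-12,6-olide
Product: 29 (6R,7S,8S,9S)-15-[(tert-butyldiphenylsilyl)oxy]-9,14-(isopropylidenedioxy)-8-[(4-methoxybenzyl)oxy]germacra-1(10),4,11(13)-trien-12,6-olide, via ammonium iodide 28 (not isolated)
Conditions: MeI, MeOH, rt; then NaHCO3, CH2Cl2/H2O, rt
Reagents that add atoms: none
Why: Quaternisation and mild-base elimination of trimethylamine give the α-methylene lactone.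

Step 16
Reactants: 29 (6R,7S,8S,9S)-15-[(tert-butyldiphenylsilyl)oxy]-9,14-(isopropylidenedioxy)-8-[(4-methoxybenzyl)oxy]germacra-1(10),4,11(13)-trien-12,6-olide
Product: 30 (6R,7R,8S,9S)-15-[(tert-butyldiphenylsilyl)oxy]-8-hydroxy-9,14-(isopropylidenedioxy)germacra-1(10),4,11(13)-trien-12,6-olide
Conditions: DDQ, CH2Cl2/pH 7 buffer, 0 °C
Reagents that add atoms: none
Why: Oxidative cleavage of the PMB ether; the buffer protects the acetonide. The change of the C7 descriptor is a change of priorities only.

Step 17
Reactants: 30 (6R,7R,8S,9S)-15-[(tert-butyldiphenylsilyl)oxy]-8-hydroxy-9,14-(isopropylidenedioxy)germacra-1(10),4,11(13)-trien-12,6-olide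
Product: 31 (6R,7S,8S,9S)-15-[(tert-butyldiphenylsilyl)oxy]-9,14-(isopropylidenedioxy)-8-(methacryloyloxy)germacra-1(10),4,11(13)-trien-12,6-olide
Conditions: methacrylic anhydride, Et3N, DMAP (cat.), CH2Cl2, rt
Reagents that add atoms: methacrylic anhydride, C=C(C)C(=O)OC(=O)C(C)=C
Why: DMAP-catalysed acylation of the secondary alcohol; the less migration-prone ester is put on O8 while O9 is still tied up in the acetonide.

Step 18
Reactants: 31 (6R,7S,8S,9S)-15-[(tert-butyldiphenylsilyl)oxy]-9,14-(isopropylidenedioxy)-8-(methacryloyloxy)germacra-1(10),4,11(13)-trien-12,6-olide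
Product: 32 (6R,7S,8S,9S)-15-[(tert-butyldiphenylsilyl)oxy]-9,14-dihydroxy-8-(methacryloyloxy)germacra-1(10),4,11(13)-trien-12,6-olide
Conditions: AcOH/THF/H2O (3:1:1), 35 °C
Reagents that add atoms: none
Why: Mild acid hydrolysis of the isopropylidene acetal; weak acid disfavours O8-to-O9 acyl migration and spares the TBDPS ether.

Step 19
Reactants: 32 (6R,7S,8S,9S)-15-[(tert-butyldiphenylsilyl)oxy]-9,14-dihydroxy-8-(methacryloyloxy)germacra-1(10),4,11(13)-trien-12,6-olide
Product: 33 (6R,7S,8S,9S)-15-[(tert-butyldiphenylsilyl)oxy]-9-hydroxy-8-(methacryloyloxy)-14-oxogermacra-1(10),4,11(13)-trien-12,6-olide (C1=C10 ring-trans)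
Conditions: TEMPO (10 mol%), PhI(OAc)2 (1.2 equiv), CH2Cl2, 0 °C → rt
Reagents that add atoms: none
Why: The oxoammonium oxidant should take the primary allylic alcohol well before the secondary one; C15 is still silylated.

Step 20
Reactants: 33 (6R,7S,8S,9S)-15-[(tert-butyldiphenylsilyl)oxy]-9-hydroxy-8-(methacryloyloxy)-14-oxogermacra-1(10),4,11(13)-trien-12,6-olide (C1=C10 ring-trans)
Product: 34 (6R,7S,8S,9S)-15-[(tert-butyldiphenylsilyl)oxy]-9-hydroxy-8-(methacryloyloxy)-14-oxogermacra-1(10),4,11(13)-trien-12,6-olide (C1=C10 ring-cis)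
Conditions: I2 (5 mol%), CH2Cl2, visible light, rt
Reagents that add atoms: none
Why: Iodine-atom addition, rotation and elimination equilibrate the trisubstituted enal. The ring-cis isomer has C2 trans to the formyl group and no trans-cyclodecene, so it should be the thermodynamic product; the radical path avoids enolate chemistry next to C9.

Step 21
Reactants: 34 (6R,7S,8S,9S)-15-[(tert-butyldiphenylsilyl)oxy]-9-hydroxy-8-(methacryloyloxy)-14-oxogermacra-1(10),4,11(13)-trien-12,6-olide (C1=C10 ring-cis)
Product: 35 (6R,7S,8S,9S)-9-acetoxy-15-[(tert-butyldiphenylsilyl)oxy]-8-(methacryloyloxy)-14-oxogermacra-1(10),4,11(13)-trien-12,6-olide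
Conditions: Ac2O, pyridine, CH2Cl2, 0 °C → rt
Reagents that add atoms: acetic anhydride, CC(=O)OC(C)=O
Why: Acetylation of the secondary allylic alcohol; no DMAP is used so that the Baylis–Hillman-type acetate formed is not displaced by a nucleophilic catalyst.

Step 22
Reactants: 35 (6R,7S,8S,9S)-9-acetoxy-15-[(tert-butyldiphenylsilyl)oxy]-8-(methacryloyloxy)-14-oxogermacra-1(10),4,11(13)-trien-12,6-olide
Product: 36 (6R,7S,8S,9S)-9-acetoxy-15-hydroxy-8-(methacryloyloxy)-14-oxogermacra-1(10),4,11(13)-trien-12,6-olide (both ring alkenes ring-cis)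
Conditions: HF·pyridine, pyridine, THF, 0 °C → rt
Reagents that add atoms: none
Why: Buffered fluoride removes the last silyl ether without base, so esters, enal and Michael acceptors should be untouched.

## Compound list

1 | (3-methoxyphenyl)methanol | COc1cccc(CO)c1 | starting material
2 | (5-methoxycyclohexa-1,4-dien-1-yl)methanol | COC1=CCC=C(CO)C1 | intermediate (not isolated)
3 | 3-(hydroxymethyl)cyclohex-2-en-1-one | O=C1C=C(CO)CCC1 | intermediate
4 | 3-{[(tert-butyldiphenylsilyl)oxy]methyl}cyclohex-2-en-1-one | O=C1C=C(CO[Si](c2ccccc2)(c2ccccc2)C(C)(C)C)CCC1 | intermediate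
5 | tert-butyl{[3-(trimethylsilyloxy)cyclohexa-1,3-dien-1-yl]methoxy}diphenylsilane | C[Si](C)(C)OC1=CCCC(CO[Si](c2ccccc2)(c2ccccc2)C(C)(C)C)=C1 | intermediate
6 | 2,2-dimethyl-1,3-dioxan-5-one | CC1(C)OCC(=O)CO1 | starting material
7 | 2,2-dimethyl-4H-1,3-dioxin-5-yl trifluoromethanesulfonate | CC1(C)OCC(OS(=O)(=O)C(F)(F)F)=CO1 | intermediate
8 | tributyl({5-{[(tert-butyldiphenylsilyl)oxy]methyl}cyclohexa-1,5-dien-1-yl}oxy)stannane (tin dienolate) | CCCC[Sn](CCCC)(CCCC)OC1=CCCC(CO[Si](c2ccccc2)(c2ccccc2)C(C)(C)C)=C1 | intermediate (not isolated)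
9 | (6R)-3-{[(tert-butyldiphenylsilyl)oxy]methyl}-6-(2,2-dimethyl-4H-1,3-dioxin-5-yl)cyclohex-2-en-1-one | O=C1C=C(CO[Si](c2ccccc2)(c2ccccc2)C(C)(C)C)CC[C@@H]1C1=COC(C)(C)OC1 | intermediate
10 | (4-methoxyphenyl)methanol | COc1ccc(CO)cc1 | starting material
11 | trichloroethylene | ClC=C(Cl)Cl | starting material
12 | 1-({[(E)-1,2-dichloroethenyl]oxy}methyl)-4-methoxybenzene | Cl/C=C(/Cl)OCc1ccc(OC)cc1 | intermediate
13 | tert-butyl(2-iodoethoxy)dimethylsilane | CC(C)(C)[Si](C)(C)OCCI | starting material
14 | lithium [(4-methoxybenzyl)oxy]acetylide | [Li]C#COCc1ccc(OC)cc1 | intermediate (not isolated)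
15 | tert-butyl({4-[(4-methoxybenzyl)oxy]but-3-yn-1-yl}oxy)dimethylsilane | COc1ccc(COC#CCCO[Si](C)(C)C(C)(C)C)cc1 | intermediate
16 | chlorobis(cyclopentadienyl){4-[(tert-butyldimethylsilyl)oxy]-1-[(4-methoxybenzyl)oxy]but-1-en-2-yl}zirconium (Zr trans to the ether oxygen) | Cl[Zr](/C(CCO[Si](C)(C)C(C)(C)C)=C/OCc1ccc(OC)cc1)(C1C=CC=C1)C1C=CC=C1 | intermediate (not isolated)
17 | tert-butyl({(3E)-3-iodo-4-[(4-methoxybenzyl)oxy]but-3-en-1-yl}oxy)dimethylsilane | COc1ccc(CO/C=C(/I)CCO[Si](C)(C)C(C)(C)C)cc1 | intermediate
18 | {4-[(tert-butyldimethylsilyl)oxy]-1-[(4-methoxybenzyl)oxy]but-1-en-2-yl}lithium (Li trans to the ether oxygen) | [Li]/C(CCO[Si](C)(C)C(C)(C)C)=C/OCc1ccc(OC)cc1 | intermediate (not isolated)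
19 | (1R,6R)-1-{(1E)-4-[(tert-butyldimethylsilyl)oxy]-1-[(4-methoxybenzyl)oxy]but-1-en-2-yl}-3-{[(tert-butyldiphenylsilyl)oxy]methyl}-6-(2,2-dimethyl-4H-1,3-dioxin-5-yl)cyclohex-2-en-1-ol (arms trans) | O[C@]1(/C(CCO[Si](C)(C)C(C)(C)C)=C/OCc2ccc(OC)cc2)C=C(CO[Si](c2ccccc2)(c2ccccc2)C(C)(C)C)CC[C@@H]1C1=COC(C)(C)OC1 | intermediate (key-step precursor)
20 | potassium alkoxide of 19 | [K+].[O-][C@]1(/C(CCO[Si](C)(C)C(C)(C)C)=C/OCc2ccc(OC)cc2)C=C(CO[Si](c2ccccc2)(c2ccccc2)C(C)(C)C)CC[C@@H]1C1=COC(C)(C)OC1 | intermediate (not isolated)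
21 | potassium (8S,9S)-enolate of 22 (C6=C7 with C5 trans to C8; C1=C10 ring-trans; C4=C5 ring-cis) | COc1ccc(CO[C@H]2/C(CCO[Si](C)(C)C(C)(C)C)=C(\[O-])/C=C(/CO[Si](c3ccccc3)(c3ccccc3)C(C)(C)C)CC/C=C3\COC(C)(C)O[C@H]23)cc1.[K+] | intermediate (not isolated)
22 | (7R,8S,9S)-12-[(tert-butyldimethylsilyl)oxy]-15-[(tert-butyldiphenylsilyl)oxy]-9,14-(isopropylidenedioxy)-8-[(4-methoxybenzyl)oxy]-13-norgermacra-1(10),4-dien-6-one (C1=C10 ring-trans; C4=C5 ring-cis) | COc1ccc(CO[C@H]2[C@@H](CCO[Si](C)(C)C(C)(C)C)C(=O)/C=C(/CO[Si](c3ccccc3)(c3ccccc3)C(C)(C)C)CC/C=C3\COC(C)(C)O[C@H]23)cc1 | intermediate (key-step product)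
23 | (6R,7S,8S,9S)-6-alcohol of 22 | COc1ccc(CO[C@H]2[C@@H](CCO[Si](C)(C)C(C)(C)C)[C@H](O)/C=C(/CO[Si](c3ccccc3)(c3ccccc3)C(C)(C)C)CC/C=C3\COC(C)(C)O[C@H]23)cc1 | intermediate
24 | (6R,7S,8S,9S)-15-[(tert-butyldiphenylsilyl)oxy]-9,14-(isopropylidenedioxy)-8-[(4-methoxybenzyl)oxy]-13-norgermacra-1(10),4-diene-6,12-diol | COc1ccc(CO[C@H]2[C@@H](CCO)[C@H](O)/C=C(/CO[Si](c3ccccc3)(c3ccccc3)C(C)(C)C)CC/C=C3\COC(C)(C)O[C@H]23)cc1 | intermediate
25 | 6,12-lactol of 24 (hemiacetal carbon C12, both epimers) | COc1ccc(CO[C@H]2[C@H]4CC(O)O[C@@H]4/C=C(/CO[Si](c3ccccc3)(c3ccccc3)C(C)(C)C)CC/C=C3\COC(C)(C)O[C@H]23)cc1 | intermediate (not isolated)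
26 | (6R,7S,8S,9S)-15-[(tert-butyldiphenylsilyl)oxy]-9,14-(isopropylidenedioxy)-8-[(4-methoxybenzyl)oxy]-13-norgermacra-1(10),4-dien-12,6-olide | COc1ccc(CO[C@H]2[C@H]4CC(=O)O[C@@H]4/C=C(/CO[Si](c3ccccc3)(c3ccccc3)C(C)(C)C)CC/C=C3\COC(C)(C)O[C@H]23)cc1 | intermediate
27 | 13-(dimethylamino) lactone (Mannich base of 26, C11 epimers) | COc1ccc(CO[C@H]2[C@H]4C(CN(C)C)C(=O)O[C@@H]4/C=C(/CO[Si](c3ccccc3)(c3ccccc3)C(C)(C)C)CC/C=C3\COC(C)(C)O[C@H]23)cc1 | intermediate
28 | 13-(trimethylammonio) lactone iodide | COc1ccc(CO[C@H]2[C@H]4C(C[N+](C)(C)C)C(=O)O[C@@H]4/C=C(/CO[Si](c3ccccc3)(c3ccccc3)C(C)(C)C)CC/C=C3\COC(C)(C)O[C@H]23)cc1.[I-] | intermediate (not isolated)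
29 | (6R,7S,8S,9S)-15-[(tert-butyldiphenylsilyl)oxy]-9,14-(isopropylidenedioxy)-8-[(4-methoxybenzyl)oxy]germacra-1(10),4,11(13)-trien-12,6-olide | COc1ccc(CO[C@H]2[C@H]4C(=C)C(=O)O[C@@H]4/C=C(/CO[Si](c3ccccc3)(c3ccccc3)C(C)(C)C)CC/C=C3\COC(C)(C)O[C@H]23)cc1 | intermediate
30 | (6R,7R,8S,9S)-15-[(tert-butyldiphenylsilyl)oxy]-8-hydroxy-9,14-(isopropylidenedioxy)germacra-1(10),4,11(13)-trien-12,6-olide | O[C@H]1[C@H]2C(=C)C(=O)O[C@@H]2/C=C(/CO[Si](c3ccccc3)(c3ccccc3)C(C)(C)C)CC/C=C3\COC(C)(C)O[C@H]13 | intermediate
31 | (6R,7S,8S,9S)-15-[(tert-butyldiphenylsilyl)oxy]-9,14-(isopropylidenedioxy)-8-(methacryloyloxy)germacra-1(10),4,11(13)-trien-12,6-olide | C=C(C)C(=O)O[C@H]1[C@H]2C(=C)C(=O)O[C@@H]2/C=C(/CO[Si](c3ccccc3)(c3ccccc3)C(C)(C)C)CC/C=C3\COC(C)(C)O[C@H]13 | intermediate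
32 | (6R,7S,8S,9S)-15-[(tert-butyldiphenylsilyl)oxy]-9,14-dihydroxy-8-(methacryloyloxy)germacra-1(10),4,11(13)-trien-12,6-olide (C1=C10 ring-trans) | C=C(C)C(=O)O[C@H]1[C@H]2C(=C)C(=O)O[C@@H]2/C=C(/CO[Si](c3ccccc3)(c3ccccc3)C(C)(C)C)CC/C=C(\CO)[C@@H]1O | intermediate
33 | (6R,7S,8S,9S)-15-[(tert-butyldiphenylsilyl)oxy]-9-hydroxy-8-(methacryloyloxy)-14-oxogermacra-1(10),4,11(13)-trien-12,6-olide (C1=C10 ring-trans) | C=C(C)C(=O)O[C@H]1[C@H]2C(=C)C(=O)O[C@@H]2/C=C(/CO[Si](c3ccccc3)(c3ccccc3)C(C)(C)C)CC/C=C(\C=O)[C@@H]1O | intermediate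
34 | (6R,7S,8S,9S)-15-[(tert-butyldiphenylsilyl)oxy]-9-hydroxy-8-(methacryloyloxy)-14-oxogermacra-1(10),4,11(13)-trien-12,6-olide (C1=C10 ring-cis) | C=C(C)C(=O)O[C@H]1[C@H]2C(=C)C(=O)O[C@@H]2/C=C(/CO[Si](c3ccccc3)(c3ccccc3)C(C)(C)C)CC/C=C(/C=O)[C@@H]1O | intermediate
35 | (6R,7S,8S,9S)-9-acetoxy-15-[(tert-butyldiphenylsilyl)oxy]-8-(methacryloyloxy)-14-oxogermacra-1(10),4,11(13)-trien-12,6-olide (both ring alkenes ring-cis) | C=C(C)C(=O)O[C@H]1[C@H]2C(=C)C(=O)O[C@@H]2/C=C(/CO[Si](c3ccccc3)(c3ccccc3)C(C)(C)C)CC/C=C(/C=O)[C@@H]1OC(C)=O | intermediate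
36 | (6R,7S,8S,9S)-9-acetoxy-15-hydroxy-8-(methacryloyloxy)-14-oxogermacra-1(10),4,11(13)-trien-12,6-olide (CNP0147326.4) | C=C(C)C(=O)O[C@H]1[C@H]2C(=C)C(=O)O[C@@H]2/C=C(/CO)CC/C=C(/C=O)[C@@H]1OC(C)=O | target

## Step count and risks

Total step count: 22. Longest linear sequence: 18 steps (steps 1, 2, 3, 5 and 9–22, from compound 1).

Steps least certain to work:

**Step 10 (key step).**
- What may go wrong: loss of the C8 PMB-oxide from the long-lived potassium enolate (E1cB), a slow [3,3] shift because both bond-forming termini carry donor oxygens, and protonation of C7 after the ring has relaxed, which would erode the C7 configuration.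
- Fallback, from 19 back to 22: after the rearrangement at 0 °C the enolate is silylated at −78 °C (TMSCl, Et3N) and isolated as the trimethylsilyl enol ether F1. C7 is then protonated in a separate, kinetically controlled protodesilylation (citric acid, MeOH, −20 °C) to give 22. This replaces one-pot enolate protonation by a trapped enol ether and a separate C-protonation.

**Step 5.**
- What may go wrong: low enantioselectivity or partial racemisation of the acidic α′-centre, and coupling at the γ-position of the dienolate.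
- Fallback, from 4 and 7 back to 9:
  1. The lithium enolate of 4 (LiHMDS) is alkenylated with 7 under Pd2(dba)3/XPhos to the racemic ketone F2.
  2. F2 is hydrogenated with dynamic kinetic resolution (RuCl2[(S)-xylBINAP][(S)-DAIPEN] or its antipode, t-BuOK, i-PrOH, H2), which is chemoselective for the carbonyl group, to the cis allylic alcohol F3.
  3. F3 is reoxidised with Dess–Martin periodinane/NaHCO3 to 9.

**Step 8.**
- What may go wrong: hydrozirconation with the opposite regiochemistry (zirconium on the oxygen-bearing carbon), or decomposition of the benzylic ynol ether.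
- Fallback, from 10 back to 17: commercial tert-butyl(but-3-yn-1-yloxy)dimethylsilane F4 adds iodine to give the (E)-1,2-diiodoalkene F5. Its less hindered terminal C–I bond is coupled with alcohol 10 with retention (CuI, i.e. copper monoiodide, 3,4,7,8-tetramethyl-1,10-phenanthroline, Cs2CO3, toluene, 80 °C) to give 17.

**Step 9.**
- What may go wrong: anti elimination of lithium PMB-oxide from the β-alkoxyalkenyllithium, enolisation of 9, and incomplete facial selectivity.
- Fallback, from 15 back to 19: the alkenylzirconocene 16 made from 15 is transmetallated with Me2Zn to the alkenyl(methyl)zinc F6. F6 is added to 9 with Ti(OiPr)4 and a bis(sulfonamide) diol ligand; no alkenyllithium and no vinyl iodide are involved.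

**Step 11.**
- What may go wrong: hydride delivery to the other carbonyl face after a conformational change of the ring, or 1,4-reduction.
- Fallback, from 22 back to 23: if the 6-epimeric alcohol F7 is formed, it is inverted by Mitsunobu esterification (4-nitrobenzoic acid, PPh3, DIAD) to the 6R ester F8. Methanolysis (K2CO3, MeOH) gives 23.

**Step 20.**
- What may go wrong: incomplete equilibration or an equilibrium that leaves much ring-trans isomer, and iodine-mediated transannular etherification by the free C9 hydroxyl.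
- Fallback, from 33 back to 34: triplet-sensitised photoisomerisation (thioxanthone, 405 nm, MeCN) to a photostationary mixture, with chromatographic separation and recycling of 33. This fallback makes no new compound (F0).

## Further compounds

F1 | step 10 | trimethylsilyl enol ether of 22 (C6–OTMS, C6=C7 with C5 trans to C8) | COc1ccc(CO[C@H]2/C(CCO[Si](C)(C)C(C)(C)C)=C(\O[Si](C)(C)C)/C=C(/CO[Si](c3ccccc3)(c3ccccc3)C(C)(C)C)CC/C=C3\COC(C)(C)O[C@H]23)cc1
F2 | step 5 | racemic 3-{[(tert-butyldiphenylsilyl)oxy]methyl}-6-(2,2-dimethyl-4H-1,3-dioxin-5-yl)cyclohex-2-en-1-one | O=C1C=C(CO[Si](c2ccccc2)(c2ccccc2)C(C)(C)C)CCC1C1=COC(C)(C)OC1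
F3 | step 5 | (1R,6R)-3-{[(tert-butyldiphenylsilyl)oxy]methyl}-6-(2,2-dimethyl-4H-1,3-dioxin-5-yl)cyclohex-2-en-1-ol (cis) | O[C@@H]1C=C(CO[Si](c2ccccc2)(c2ccccc2)C(C)(C)C)CC[C@@H]1C1=COC(C)(C)OC1
F4 | step 8 | tert-butyl(but-3-yn-1-yloxy)dimethylsilane | C#CCCO[Si](C)(C)C(C)(C)C
F5 | step 8 | tert-butyl{[(3E)-3,4-diiodobut-3-en-1-yl]oxy}dimethylsilane | I/C=C(/I)CCO[Si](C)(C)C(C)(C)C
F6 | step 9 | {4-[(tert-butyldimethylsilyl)oxy]-1-[(4-methoxybenzyl)oxy]but-1-en-2-yl}(methyl)zinc | C[Zn]/C(CCO[Si](C)(C)C(C)(C)C)=C/OCc1ccc(OC)cc1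
F7 | step 11 | (6S,7S,8S,9S)-6-epimer of 23 | COc1ccc(CO[C@H]2[C@@H](CCO[Si](C)(C)C(C)(C)C)[C@@H](O)/C=C(/CO[Si](c3ccccc3)(c3ccccc3)C(C)(C)C)CC/C=C3\COC(C)(C)O[C@H]23)cc1
F8 | step 11 | 6-O-(4-nitrobenzoyl) ester of 23 | COc1ccc(CO[C@H]2[C@@H](CCO[Si](C)(C)C(C)(C)C)[C@H](OC(=O)c4ccc(cc4)[N+](=O)[O-])/C=C(/CO[Si](c3ccccc3)(c3ccccc3)C(C)(C)C)CC/C=C3\COC(C)(C)O[C@H]23)cc1
F0 | step 20 | none | none
A1 | alternative 1 | ten-membered dienamine ester (pyrrolidine on C9, methyl ester C14 on C10, C1=C2 and C9=C10 unsaturation) | COc1ccc(CO[C@H]2[C@@H](C(=C)CO[Si](CC)(CC)CC)[C@H](O[Si](CC)(CC)CC)/C=C(/CO[Si](c3ccccc3)(c3ccccc3)C(C)(C)C)C/C=C/C(C(=O)OC)=C2/N3CCCC3)cc1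
A2 | alternative 2 | 6,9-O-di-tert-butylsilylene-bridged ring-cis,ring-cis germacra-1(10),4-dien-14-al with C7 methyl acrylate arm | COc1ccc(CO[C@H]2[C@@H](C(=C)C(=O)OC)[C@H](O[Si]3(C(C)(C)C)C(C)(C)C)/C=C(/CO[Si](c4ccccc4)(c4ccccc4)C(C)(C)C)CC/C=C(/C=O)[C@@H]2O3)cc1
A3 | alternative 3 | 8-hydroxy-9-[(4-methoxybenzyl)oxy] germacranolide with α-methylene lactone (14-O-TBS, 15-O-TBDPS) | O[C@H]1[C@H]2C(=C)C(=O)O[C@@H]2/C=C(/CO[Si](c2ccccc2)(c2ccccc2)C(C)(C)C)CC/C=C(/CO[Si](C)(C)C(C)(C)C)[C@@H]1OCc1ccc(OC)cc1
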